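**Plan**
Retrosynthesis (ent-kaurane numbering): the C15 and C11 carbinols are adjusted last; ring A is cut at C5–C10 to a ring-fused C9–C10–C11 cyclopropanol carrying a C5=C6 alkenyl boronate; the cyclopropane and the lactone go back to a bicyclic silyl enol ether, ethyl diazoacetate (C10, C20) and aldehyde 16 (C1–C6); ring D is cut at C13–C16; ring C comes from 3-methoxybenzoic acid.
Forward order: ring C (Birch reductive alkylation), ring D (vinyl-radical cyclization), cyclopropane and then the δ-lactone, ring A last.
Enabling feature: the C11 oxygen is β to the spiro carbon C10 (C11–C9–C10), so C10 is the homoenolate carbon of a ring C ketone and can be stored as a cyclopropanol; the C6 hydroxyl sits one carbon from C5, so a C5=C6–B unit accepts the C10 radical and the boron later becomes that hydroxyl.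
Stereochemistry: C8 by resolution (C13 follows from the bicycle), C9 by cyclopropanation on the C14 face, C1 by CBS reduction, C10 and C5 in the key step (chair transition state), C11 by Mitsunobu inversion, C15 by Luche reduction.

Key step: step 16

Remark: ent-kaurane numbering of the target is used for all intermediates (ring A = C1–C5, C10; lactone = C7, O, C20, C10, C9, C8; ring C = C8, C9, C11–C14; bridge C15–C16; methylidene C17).
Remark: the 1-phenylethylamine enantiomer used is the one that forms the less soluble salt with the (S)-acid 7.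
Remark: ester 13 is taken as commercial; otherwise it is one step from isobutyraldehyde and methyl acrylate.

**Step 1**
Reactants: 1 3-methoxybenzoic acid; 2 2,3-dibromoprop-1-ene
Product: 3 (±)-1-(2-bromoprop-2-en-1-yl)-3-methoxycyclohexa-2,5-diene-1-carboxylic acid
Conditions: Li, NH3(l), THF, −78 °C; isoprene (quench of excess Li); then 2; NH4Cl
Reagents that add atoms: none
Why: Birch reductive alkylation: dissolving-metal reduction gives the carboxylate-stabilized dienolate, which is alkylated at the ipso carbon by the allylic bromide and creates the C8 quaternary centre next to the C9=C11 enol ether.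

**Step 2**
Reactants: 3
Product: 5 (±)-1-(2-bromoprop-2-en-1-yl)-5-oxocyclohex-3-ene-1-carboxylic acid, via β,γ-enone acid 4 (not isolated)
Conditions: 2 M HCl, THF, 50 °C
Reagents that add atoms: water, O
Why: Acid hydrolysis of the methyl enol ether gives the C11 ketone and acid-catalysed isomerization then moves C13=C14 into conjugation, the standard sequel to a Birch reduction.

**Step 3**
Reactants: 5
Product: 7 (S)-1-(2-bromoprop-2-en-1-yl)-5-oxocyclohex-3-ene-1-carboxylic acid, via phenylethylammonium salt 6 (not isolated)
Conditions: the appropriate enantiomer of 1-phenylethylamine, acetone, crystallization; then 1 M HCl, EtOAc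
Reagents that add atoms: none
Why: Classical resolution through the diastereomeric ammonium salt supplies C8 as a single enantiomer, from which all later stereocentres are relayed.

**Step 4**
Reactants: 7
Product: 8 methyl (S)-1-(2-bromoprop-2-en-1-yl)-5-oxocyclohex-3-ene-1-carboxylate
Conditions: MeI, K2CO3, DMF, rt
Reagents that add atoms: iodomethane, CI
Why: SN2 O-alkylation of the carboxylate gives the methyl ester that later acts as the lactone acyl donor.

**Step 5**
Reactants: 8
Product: 9 methyl (R)-1-(2-bromoprop-2-en-1-yl)-5-[(tert-butyldimethylsilyl)oxy]cyclohexa-3,5-diene-1-carboxylate (C8 unchanged in space)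
Conditions: LiN(i-Pr)2, THF, −78 °C; TBSCl, HMPA
Reagents that add atoms: tert-butyldimethylsilyl chloride, CC(C)(C)[Si](C)(C)Cl
Why: Kinetic α′-deprotonation of the enone and O-silylation give the cross-conjugated 2-siloxy diene, which fixes the enol ether at C9=C11.

**Step 6**
Reactants: 9
Product: 10 methyl 3-[(tert-butyldimethylsilyl)oxy]-6-methylidenebicyclo[3.2.1]oct-2-ene-1-carboxylate (bridgeheads C8 and C13 as in the target)
Conditions: Bu3SnH (slow addition), AIBN, benzene, 80 °C
Reagents that add atoms: none
Why: Tin-mediated vinyl-radical cyclization, 5-exo-trig onto C13 (the diene terminus), should close ring D and leave the C16 methylidene; the 2-siloxyallyl radical is expected to take hydrogen at C12 rather than at the neopentyl C9, which keeps the enol ether at C9=C11, and C13 is fixed by the bridged geometry.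

**Step 7**
Reactants: 10; 11 ethyl diazoacetate
Product: 12 siloxycyclopropane diester (C10 bearing H and CO2Et bridges C9 and C11 on the C14 face; H9 and the silyloxy group face the C15–C16 bridge; both C10 epimers)
Conditions: Rh2(OAc)4 (1 mol %), CH2Cl2, rt, slow addition of 11
Reagents that add atoms: none
Why: Carbenoid cyclopropanation of the electron-rich silyl enol ether (a donor–acceptor cyclopropane synthesis), expected on the face of the one-carbon bridge C14 and faster than at the 1,1-disubstituted C16=C17 alkene, forms C9–C10 and C10–C11 and sets C9.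

**Step 8**
Reactants: 13 methyl 4,4-dimethyl-5-oxopentanoate; 14 2-(dichloromethyl)-4,4,5,5-tetramethyl-1,3,2-dioxaborolane
Product: 15 methyl (E)-4,4-dimethyl-6-(4,4,5,5-tetramethyl-1,3,2-dioxaborolan-2-yl)hex-5-enoate
Conditions: CrCl2, LiI, THF, rt
Reagents that add atoms: none
Why: Takai–Utimoto boron olefination with the gem-dichromium reagent from 14 gives the (E)-alkenyl boronate from the hindered aldehyde.

**Step 9**
Reactants: 15
Product: 16 (E)-4,4-dimethyl-6-(4,4,5,5-tetramethyl-1,3,2-dioxaborolan-2-yl)hex-5-enal
Conditions: i-Bu2AlH, CH2Cl2, −78 °C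
Reagents that add atoms: none
Why: Partial reduction of the ester to the aldehyde at low temperature relies on the stable tetrahedral aluminium hemiacetal.

**Step 10**
Reactants: 12; 16
Product: 17 aldol adduct (C10 now carries CO2Et on the ring C side, cis to C8, and the 1-hydroxy chain C1–C6 on the outer side; both C1 epimers)
Conditions: LiN(i-Pr)2, THF, −78 °C; then 16
Reagents that add atoms: none
Why: Deprotonation of the cyclopropane C–H next to the ester gives an ester enolate that undergoes aldol addition to 16 from the outer face of the three-membered ring, so the ester carbon C20 ends cis to C8 as the lactone needs; the C1 carbinol mixture is corrected in steps 12 and 13.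

**Step 11**
Reactants: 17
Product: 19 lactone alcohol (δ-lactone C7(=O)–O–C20 closed onto C10; C1–OH epimers), via diol ester 18 (not isolated)
Conditions: LiBH4, MeOH (1 equiv), THF, 0 °C to rt
Reagents that add atoms: none
Why: Hydroxyl-assisted borohydride reduction should take the β-hydroxy ethyl ester selectively over the hindered bridgehead methyl ester, and the C20 alkoxide, held cis to C8, then closes the δ-lactone by transesterification (the outer C1 hydroxyl cannot reach C7).

**Step 12**
Reactants: 19
Product: 20 lactone ketone (C1=O)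
Conditions: Dess–Martin periodinane, NaHCO3, CH2Cl2, rt
Reagents that add atoms: none
Why: Dess–Martin oxidation converts the epimeric C1 carbinols into one ketone so that C1 can be set by reagent control.

**Step 13**
Reactants: 20
Product: 21 (1S)-carbinol
Conditions: (R)-2-methyl-CBS-oxazaborolidine, catecholborane, toluene, −78 °C
Reagents that add atoms: none
Why: Corey–Bakshi–Shibata reduction, with the quaternary cyclopropane carbon as the large group and the CH2 chain as the small group, should give the (1S)-carbinol under reagent control, and catecholborane leaves the alkenes and the boronate untouched at this temperature.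

**Step 14**
Reactants: 21
Product: 22 (1S)-acetate
Conditions: Ac2O, DMAP, Et3N, CH2Cl2, 0 °C
Reagents that add atoms: acetic anhydride, CC(=O)OC(C)=O
Why: DMAP-catalysed acylation of the only free hydroxyl installs the C1 acetate before other hydroxyls are unveiled.

**Step 15**
Reactants: 22
Product: 23 cyclopropanol (C11–OH free; C9–C10–C11 ring on the C14 face)
Conditions: TBAF, AcOH, THF, 0 °C
Reagents that add atoms: none
Why: Buffered fluoride desilylation frees the tertiary cyclopropanol needed for O–H-based radical generation without acetate migration or loss of the boronate.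

**Step 16**
Reactants: 23
Product: 24 spiro ketone (ring A closed; C11 ketone; C6–B(pin); C5, C9, C10 as in the target)
Conditions: [Ir(dF(CF3)ppy)2(dtbbpy)]PF6 (2 mol %), 2,4,6-collidine, MeCN/H2O, blue LEDs, rt, degassed
Reagents that add atoms: none
Why: Proposed new method: base-assisted single-electron oxidation of the cyclopropanol O–H by the excited iridium photocatalyst gives an alkoxy radical whose strain-driven β-scission cleaves C10–C11, so C11 becomes the ketone and C10 a tertiary radical that adds 6-exo-trig to C5 of the alkenyl boronate, after which the α-boryl radical at C6 is reduced by the reduced photocatalyst and protonated. The closest known reaction types are the photoredox ring-opening of cyclopropanols to β-keto radicals with Giese addition to electron-poor alkenes and the Giese-type addition of alkyl radicals to vinyl boronic esters; their intramolecular union on an alkenyl boronate is the new element. Ring A closes in the 6-exo-trig mode through a chair transition state. C10 is controlled by the C1 acetate and the C9 arm taking equatorial positions, which brings C5 onto the face of C10 syn to H9, and C5 is controlled by the CH–B carbon lying equatorial in the same chair. The step needs β-scission toward C10 rather than C9 and cyclization faster than quenching of the tertiary radical; the first is secured by radical stability and retention of the six-membered ring C, the second by the absence of any hydrogen-atom donor and by the gem-dimethyl group at C4.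

**Step 17**
Reactants: 24
Product: 25 11-epi alcohol (C11–OH on the C14 face)
Conditions: NaBH4, MeOH, −20 °C
Reagents that add atoms: none
Why: Borohydride reduction of the ring C ketone, run at once to avoid epimerization at C9, should deliver hydride from the face of the C15–C16 bridge because the C14 face is screened by the axial C9–C10 bond and ring A, giving the 11-epi alcohol.

**Step 18**
Reactants: 25
Product: 26 11-chloroacetate (C11–O inverted, now syn to H9)
Conditions: PPh3, DIAD, ClCH2CO2H, toluene, 0 °C to rt
Reagents that add atoms: chloroacetic acid, OC(=O)CCl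
Why: Mitsunobu reaction inverts C11 by SN2 attack from the same accessible bridge face, placing the oxygen as in the target, and the chloroacetate can be removed later without touching the C1 acetate.

**Step 19**
Reactants: 26
Product: 27 11-alcohol (C11 as in the target)
Conditions: thiourea, NaHCO3, EtOH, 50 °C
Reagents that add atoms: none
Why: Thiourea cleaves chloroacetates selectively by S-alkylation and cyclization, leaving the acetate and the lactone intact.

**Step 20**
Reactants: 27
Product: 28 15-deoxy target (C6–OH)
Conditions: NaBO3·4H2O, THF/H2O, rt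
Reagents that add atoms: sodium perborate, [Na+].[Na+].O[B-]1(O)OO[B-](O)(O)OO1
Why: Perborate oxidation of the primary alkyl boronate proceeds by 1,2-migration from boron to oxygen and turns the radical-acceptor handle into the C6 hydroxyl under conditions mild enough for the acetate and lactone.

**Step 21**
Reactants: 28
Product: 29 15-epi allylic alcohol (C15–OH on the outer face of the two-carbon bridge)
Conditions: SeO2 (0.5 equiv), t-BuOOH, CH2Cl2, rt
Reagents that add atoms: tert-butyl hydroperoxide, CC(C)(C)OO; selenium dioxide, O=[Se]=O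
Why: Selenium dioxide allylic oxidation (ene reaction, then [2,3]-sigmatropic shift) hydroxylates C15, the only allylic methylene of the exocyclic alkene, with the double bond returning to C16=C17; attack from the outer face is expected to give the 15-epimer.

**Step 22**
Reactants: 29
Product: 30 C15 enone
Conditions: MnO2, CH2Cl2, rt
Reagents that add atoms: none
Why: MnO2 oxidizes the allylic C15 alcohol selectively in the presence of the saturated secondary C11 and primary C6 hydroxyls.

**Step 23**
Reactants: 30
Product: 31 target CNP0210922.1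
Conditions: NaBH4, CeCl3·7H2O, MeOH, −78 °C
Reagents that add atoms: none
Why: Luche reduction gives 1,2-reduction of the enone with hydride from the outer face of the two-carbon bridge, so the C15 hydroxyl ends on the face of C9 and C11 as in the target.

**Compound list**
1 | 3-methoxybenzoic acid | COc1cccc(C(=O)O)c1 | starting material
2 | 2,3-dibromoprop-1-ene | C=C(Br)CBr | starting material
3 | (±)-1-(2-bromoprop-2-en-1-yl)-3-methoxycyclohexa-2,5-diene-1-carboxylic acid | C=C(Br)CC1(C(=O)O)C=CCC(OC)=C1 | intermediate
4 | (±)-1-(2-bromoprop-2-en-1-yl)-5-oxocyclohex-2-ene-1-carboxylic acid (β,γ-enone, not isolated) | C=C(Br)CC1(C(=O)O)CC(=O)CC=C1 | intermediate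
5 | (±)-1-(2-bromoprop-2-en-1-yl)-5-oxocyclohex-3-ene-1-carboxylic acid | C=C(Br)CC1(C(=O)O)CC(=O)C=CC1 | intermediate
6 | 1-phenylethylammonium (S)-1-(2-bromoprop-2-en-1-yl)-5-oxocyclohex-3-ene-1-carboxylate (not isolated; hand of the amine not drawn) | C=C(Br)C[C@@]1(C(=O)[O-])CC(=O)C=CC1.CC([NH3+])c1ccccc1 | intermediate
7 | (S)-1-(2-bromoprop-2-en-1-yl)-5-oxocyclohex-3-ene-1-carboxylic acid | C=C(Br)C[C@@]1(C(=O)O)CC(=O)C=CC1 | intermediate
8 | methyl (S)-1-(2-bromoprop-2-en-1-yl)-5-oxocyclohex-3-ene-1-carboxylate | C=C(Br)C[C@@]1(C(=O)OC)CC(=O)C=CC1 | intermediate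
9 | methyl (R)-1-(2-bromoprop-2-en-1-yl)-5-[(tert-butyldimethylsilyl)oxy]cyclohexa-3,5-diene-1-carboxylate | C=C(Br)C[C@@]1(C(=O)OC)C=C(O[Si](C)(C)C(C)(C)C)C=CC1 | intermediate
10 | methyl 3-[(tert-butyldimethylsilyl)oxy]-6-methylidenebicyclo[3.2.1]oct-2-ene-1-carboxylate, C8 and C13 as in the target | C=C1[C@@H]2CC(O[Si](C)(C)C(C)(C)C)=C[C@](C2)(C(=O)OC)C1 | intermediate
11 | ethyl diazoacetate | CCOC(=O)C=[N+]=[N-] | starting material
12 | siloxycyclopropane diester: 10 with CH(CO2Et) (C10) bridging C9 and C11 on the C14 face, both C10 epimers | C=C1[C@@H]2C[C@@]3(O[Si](C)(C)C(C)(C)C)C(C(=O)OCC)[C@H]3[C@](C2)(C(=O)OC)C1 | intermediate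
13 | methyl 4,4-dimethyl-5-oxopentanoate | COC(=O)CCC(C)(C)C=O | starting material
14 | 2-(dichloromethyl)-4,4,5,5-tetramethyl-1,3,2-dioxaborolane | ClC(Cl)B1OC(C)(C)C(C)(C)O1 | starting material
15 | methyl (E)-4,4-dimethyl-6-(4,4,5,5-tetramethyl-1,3,2-dioxaborolan-2-yl)hex-5-enoate | COC(=O)CCC(C)(C)/C=C/B1OC(C)(C)C(C)(C)O1 | intermediate
16 | (E)-4,4-dimethyl-6-(4,4,5,5-tetramethyl-1,3,2-dioxaborolan-2-yl)hex-5-enal | O=CCCC(C)(C)/C=C/B1OC(C)(C)C(C)(C)O1 | intermediate
17 | aldol adduct: 12 with C10 carrying CO2Et (cis to C8) and the 1-hydroxy C1–C6 chain (outer side), C1 epimers | C=C1[C@@H]2C[C@@]3(O[Si](C)(C)C(C)(C)C)[C@](C(=O)OCC)(C(O)CCC(C)(C)/C=C/B4OC(C)(C)C(C)(C)O4)[C@H]3[C@](C2)(C(=O)OC)C1 | intermediate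
18 | diol ester: 17 with CO2Et reduced to CH2OH (C20) (not isolated) | C=C1[C@@H]2C[C@@]3(O[Si](C)(C)C(C)(C)C)[C@](CO)(C(O)CCC(C)(C)/C=C/B4OC(C)(C)C(C)(C)O4)[C@H]3[C@](C2)(C(=O)OC)C1 | intermediate
19 | lactone alcohol: δ-lactone C7(=O)–O–C20 on the siloxycyclopropane, C1–OH epimers | C=C1[C@@H]2C[C@]3(O[Si](C)(C)C(C)(C)C)[C@@H]4[C@](C2)(C(=O)OC[C@]34C(O)CCC(C)(C)/C=C/B5OC(C)(C)C(C)(C)O5)C1 | intermediate
20 | lactone ketone (C1=O) | C=C1[C@@H]2C[C@]3(O[Si](C)(C)C(C)(C)C)[C@@H]4[C@](C2)(C(=O)OC[C@]34C(=O)CCC(C)(C)/C=C/B5OC(C)(C)C(C)(C)O5)C1 | intermediate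
21 | (1S)-carbinol | C=C1[C@@H]2C[C@]3(O[Si](C)(C)C(C)(C)C)[C@@H]4[C@](C2)(C(=O)OC[C@]34[C@@H](O)CCC(C)(C)/C=C/B5OC(C)(C)C(C)(C)O5)C1 | intermediate
22 | (1S)-acetate | C=C1[C@@H]2C[C@]3(O[Si](C)(C)C(C)(C)C)[C@@H]4[C@](C2)(C(=O)OC[C@]34[C@@H](OC(C)=O)CCC(C)(C)/C=C/B5OC(C)(C)C(C)(C)O5)C1 | intermediate
23 | cyclopropanol (C11–OH free) | C=C1[C@@H]2C[C@]3(O)[C@@H]4[C@](C2)(C(=O)OC[C@]34[C@@H](OC(C)=O)CCC(C)(C)/C=C/B5OC(C)(C)C(C)(C)O5)C1 | intermediate
24 | spiro ketone: ring A closed, C11 ketone, C6–B(pin) | C=C1[C@@H]2CC(=O)[C@@H]3[C@](C2)(C(=O)OC[C@]32[C@@H](OC(C)=O)CCC(C)(C)[C@H]2CB4OC(C)(C)C(C)(C)O4)C1 | intermediate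
25 | 11-epi alcohol (C11–OH on the C14 face) | C=C1[C@@H]2C[C@@H](O)[C@@H]3[C@](C2)(C(=O)OC[C@]32[C@@H](OC(C)=O)CCC(C)(C)[C@H]2CB4OC(C)(C)C(C)(C)O4)C1 | intermediate
26 | 11-chloroacetate (C11–O syn to H9) | C=C1[C@@H]2C[C@H](OC(=O)CCl)[C@@H]3[C@](C2)(C(=O)OC[C@]32[C@@H](OC(C)=O)CCC(C)(C)[C@H]2CB4OC(C)(C)C(C)(C)O4)C1 | intermediate
27 | 11-alcohol (C11 as in the target), C6–B(pin) | C=C1[C@@H]2C[C@H](O)[C@@H]3[C@](C2)(C(=O)OC[C@]32[C@@H](OC(C)=O)CCC(C)(C)[C@H]2CB4OC(C)(C)C(C)(C)O4)C1 | intermediate
28 | 15-deoxy target (C6–OH, C11–OH, C1–OAc) | C=C1[C@@H]2C[C@H](O)[C@@H]3[C@](C2)(C(=O)OC[C@]32[C@@H](OC(C)=O)CCC(C)(C)[C@H]2CO)C1 | intermediate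
29 | 15-epi allylic alcohol | C=C1[C@@H]2C[C@H](O)[C@@H]3[C@](C2)(C(=O)OC[C@]32[C@@H](OC(C)=O)CCC(C)(C)[C@H]2CO)[C@H]1O | intermediate
30 | C15 enone | C=C1[C@@H]2C[C@H](O)[C@@H]3[C@](C2)(C(=O)OC[C@]32[C@@H](OC(C)=O)CCC(C)(C)[C@H]2CO)C1=O | intermediate
31 | CNP0210922.1 | C=C1[C@@H]2C[C@H](O)[C@@H]3[C@](C2)(C(=O)OC[C@]32[C@@H](OC(C)=O)CCC(C)(C)[C@H]2CO)[C@@H]1O | target

**Summary**
Total steps: 23. Longest linear sequence: 21 steps (steps 1–7 and 10–23).

Steps most likely to fail:

1. Step 16 (Proposed new method). The tertiary C10 radical may be quenched before it cyclizes onto the hindered alkenyl boronate, or the cyclopropanol may open ionically to the uncyclized ketone. Fallback with known chemistry: it sets out from 23. Silver-catalysed radical ring-opening chlorination (AgNO3 cat., K2S2O8, N-chlorosuccinimide) should give the tertiary β-chloro ketone F1. A tin-hydride radical cyclization of F1 (Bu3SnH, AIBN, slow addition, benzene, 80 °C) onto the alkenyl boronate then returns to the route at 24.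

2. Step 6. The hydrogen transfer to the siloxyallyl radical may show poor regiocontrol, moving the enol ether to C11=C12 and losing the handle on C9. Fallback: it sets out from 8. α′-Acetoxylation with Mn(OAc)3·2H2O (benzene, reflux) marks C9 and gives the α′-acetoxy enone F2. The same tin-hydride vinyl-radical cyclization of F2 gives the bicyclic acetoxy ketone F3. Reductive cleavage of the acetate with SmI2 (THF, −78 °C) forms the C9 enolate regiospecifically, and O-silylation with TBSOTf returns to the route at 10.

3. Step 18. The Mitsunobu inversion at the hindered C11 carbinol may fail through elimination toward C12 or through no substitution. Fallback: it sets out from 24. Reagent-controlled reduction with (R)-2-methyl-CBS-oxazaborolidine and catecholborane, delivering hydride from the C14 face, should give the C11 alcohol directly and returns to the route at 27, so no new compound arises (F0).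

**Further compounds**
F1 | step 16 | tertiary β-chloro ketone (C10–Cl, C11 ketone, ring A open, alkenyl boronate intact) | C=C1[C@@H]2CC(=O)[C@@H]3[C@](C2)(C(=O)OCC3(Cl)[C@@H](OC(C)=O)CCC(C)(C)/C=C/B4OC(C)(C)C(C)(C)O4)C1
F2 | step 6 | methyl 2-acetoxy-1-(2-bromoprop-2-en-1-yl)-3-oxocyclohex-4-ene-1-carboxylate (α′-acetoxy enone, C8 as in 8) | C=C(Br)C[C@@]1(C(=O)OC)C(OC(C)=O)C(=O)C=CC1
F3 | step 6 | methyl 2-acetoxy-6-methylidene-3-oxobicyclo[3.2.1]octane-1-carboxylate (bicyclic acetoxy ketone) | C=C1[C@@H]2CC(=O)C(OC(C)=O)[C@](C2)(C(=O)OC)C1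
F0 | step 18 | none | none
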